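**Assumptions:** ring-numbering and stereochemistry follow the target SMILES exactly. The two menthyl diastereomers of the photocycloadduct (7) are assumed separable by silica chromatography, and the one whose core matches the target is carried forward.

## Retrosynthetic overview
1. The target triol comes from LiBH4 opening of a cis-fused furofuranone lactone, which releases the C9 CH2OH and the C7′ OH together.
2. The lactone comes from a hydroxy ester by lactonization. The lactonization locks the 3,4-cis relationship, and acid epimerization at the benzylic C7 pushes the catechol aryl group exo.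
3. The hydroxy ester comes from reductive opening of an oxetane acetal, which comes from hydrogenation of a dearomatized furan.
4. **Key step:** a Paternò–Büchi [2+2] between a 2-aryl-3-furoate and vanillin acetate breaks the furan aromaticity and forms C8′–C7′ with exo selectivity, setting the like relationship of C8′/C7′.
5. Rings form in this order: oxetane (from furan plus aldehyde), THF (the furan's own O-ring), oxetane opening, then the γ-lactone last.

## Route

**Step 1**
Reactants: 1 (furan-3-carboxylic acid) + 2 (4-bromo-1,2-bis(benzyloxy)benzene)
Product: 3 (2-[3,4-bis(benzyloxy)phenyl]furan-3-carboxylic acid)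
Conditions: LDA (2.2 equiv), THF, −78 °C; ZnCl2; then 2, Pd(PPh3)4 (5 mol%), THF, 65 °C; H3O+ workup
Reagents that add atoms: none
Why: Carboxylate-directed C2 lithiation of 3-furoic acid, then transmetalation to zinc, gives a Negishi coupling that places the catechol aryl at C2 and blocks that α-position for the next step.

**Step 2**
Reactants: 3 + 4 ((−)-menthol)
Product: 5 ((1R,2S,5R)-menthyl 2-[3,4-bis(benzyloxy)phenyl]furan-3-carboxylate)
Conditions: DCC, DMAP, CH2Cl2, 0 °C→rt
Reagents that add atoms: none
Why: Steglich esterification attaches a removable chiral handle that makes the later photoadducts diastereomeric.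

**Step 3**
Reactants: 5 + 6 (vanillin acetate, 3 equiv)
Product: 7 (menthyl exo-6-(4-acetoxy-3-methoxyphenyl)-3-[3,4-bis(benzyloxy)phenyl]-2,7-dioxabicyclo[3.2.0]hept-3-ene-4-carboxylate, core matching the target C7′/C8′)
Conditions: hν (350 nm, Pyrex), PhH, rt, 24 h; silica chromatography to separate the menthyl diastereomers
Reagents that add atoms: none
Why: Furan–carbonyl Paternò–Büchi: the aldehyde triplet oxygen bonds to the free α-carbon (C5), the aryl-stabilized allylic diradical closes to a cis-fused oxetane, and the aryl group goes exo. This sets C8′ and C7′ with the required like relative configuration (C9′ becomes the acetal carbon).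
Proposed new method: the 2-aryl-3-ester substrate and the menthyl-based diastereomer separation extend Schreiber-type furan–aldehyde photocycloaddition. The 2-aryl group is meant to direct attack to the C4=C5 bond, and the ester leaves a stable push–pull enol ether.

**Step 4**
Reactants: 7 + H2
Product: 8 (saturated oxetane–THF acetal; the aryl group is endo and the ester is cis to the oxetane carbon)
Conditions: [Ir(cod)(PCy3)(py)]PF6 (10 mol%), H2 (50 bar), CH2Cl2, rt
Reagents that add atoms: none
Why: Crabtree syn-hydrogenation of the tetrasubstituted enol ether occurs from the convex face, opposite the oxetane. The ester therefore ends up cis to C7′ (C8/C8′ cis), and the benzyl ethers survive.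
Proposed new method: hydrogenation of a push–pull tetrasubstituted alkene inside a strained oxetane bicycle. The closest known reaction is Crabtree hydrogenation of hindered cyclic alkenes.

**Step 5**
Reactants: 8
Product: 9 (menthyl 2-[3,4-bis(benzyloxy)phenyl]-4-[(4-acetoxy-3-methoxyphenyl)(hydroxy)methyl]tetrahydrofuran-3-carboxylate; free C7′–OH, C9′ now CH2)
Conditions: Et3SiH (4 equiv), BF3·OEt2 (4 equiv), CH2Cl2, −78→−20 °C; then TBAF, THF, 0 °C
Reagents that add atoms: none (Et3SiH supplies hydride only; any O–SiEt3 is removed in the workup)
Why: Strain-assisted ionization of the oxetane acetal at C1 gives an oxocarbenium that Et3SiH reduces (Kishi-type reductive acetal opening), converting C9′ to CH2 and releasing C7′–OH without touching any stereocenter.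

**Step 6**
Reactants: 9
Product: 10 (4-(4-acetoxy-3-methoxyphenyl)-8-[3,4-bis(benzyloxy)phenyl]-3,7-dioxabicyclo[3.3.0]octan-2-one; cis-fused lactone, catechol aryl exo)
Conditions: p-TsOH·H2O (0.3 equiv), PhMe, 80 °C, 16 h
Reagents that add atoms: none (menthol is released)
Why: The electron-rich benzylic THF ether at C7 ionizes reversibly, while the acetate-deactivated C7′ does not. The endo/endo diaryl clash therefore drives C7 to the exo aryl, and intramolecular transesterification onto the cis ester irreversibly locks the 8,8′-cis bicyclic lactone.
Proposed new method: the epimerization and lactonization occur in one pot. The closest known reaction is acid-promoted sesamin–episesamin benzylic epimerization of furofurans combined with γ-hydroxy-ester lactonization.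

**Step 7**
Reactants: 10 + LiBH4
Product: 11 (bis-benzyl-protected target; phenol free)
Conditions: LiBH4 (6 equiv), THF, 0 °C→rt; then K2CO3, MeOH, rt
Reagents that add atoms: none
Why: Hydride reduction of the lactone cleaves the acyl–O bond, giving CH2OH at C9 and retaining the C7′–O bond and its configuration. The aryl acetate is also cleaved (directly or by the K2CO3/MeOH wash).

**Step 8**
Reactants: 11 + H2
Product: 12 (target)
Conditions: H2 (1 atm), 10% Pd/C, EtOAc/EtOH 1:1, rt, 3 h
Reagents that add atoms: none
Why: Hydrogenolysis of the two aryl benzyl ethers unmasks the catechol. The benzylic C7′–OH and C7–O bonds are left intact under these short, mild conditions.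

## Compound list
1 | furan-3-carboxylic acid | `OC(=O)c1ccoc1` | starting material
2 | 4-bromo-1,2-bis(benzyloxy)benzene | `Brc1ccc(OCc2ccccc2)c(OCc2ccccc2)c1` | starting material
3 | 2-[3,4-bis(benzyloxy)phenyl]furan-3-carboxylic acid | `OC(=O)c1ccoc1-c1ccc(OCc2ccccc2)c(OCc2ccccc2)c1` | intermediate
4 | (−)-menthol | `CC(C)[C@@H]1CC[C@@H](C)C[C@H]1O` | starting material
5 | (−)-menthyl 2-[3,4-bis(benzyloxy)phenyl]furan-3-carboxylate | `CC(C)[C@@H]1CC[C@@H](C)C[C@H]1OC(=O)c1ccoc1-c1ccc(OCc2ccccc2)c(OCc2ccccc2)c1` | intermediate
6 | vanillin acetate (4-acetoxy-3-methoxybenzaldehyde) | `COc1cc(C=O)ccc1OC(C)=O` | starting material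
7 | Paternò–Büchi exo adduct (single menthyl diastereomer) | `CC(C)[C@@H]1CC[C@@H](C)C[C@H]1OC(=O)C2=C(c3ccc(OCc4ccccc4)c(OCc4ccccc4)c3)O[C@@H]5O[C@@H](c6ccc(OC(C)=O)c(OC)c6)[C@H]25` | intermediate
8 | hydrogenated oxetane acetal | `CC(C)[C@@H]1CC[C@@H](C)C[C@H]1OC(=O)[C@@H]2[C@H](c3ccc(OCc4ccccc4)c(OCc4ccccc4)c3)O[C@@H]5O[C@@H](c6ccc(OC(C)=O)c(OC)c6)[C@H]25` | intermediate
9 | hydroxy ester (2,3-cis, 3,4-cis) | `CC(C)[C@@H]1CC[C@@H](C)C[C@H]1OC(=O)[C@@H]2[C@H](c3ccc(OCc4ccccc4)c(OCc4ccccc4)c3)OC[C@@H]2[C@@H](O)c2ccc(OC(C)=O)c(OC)c2` | intermediate
10 | cis-fused furofuranone | `COc1cc([C@H](O3)[C@H]2CO[C@H](c4ccc(OCc5ccccc5)c(OCc5ccccc5)c4)[C@H]2C3=O)ccc1OC(C)=O` | intermediate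
11 | bis-O-benzyl derivative of the target | `COc1cc([C@H](O)[C@H]2CO[C@H](c3ccc(OCc4ccccc4)c(OCc4ccccc4)c3)[C@H]2CO)ccc1O` | intermediate
12 | target | `COc1cc([C@H](O)[C@H]2CO[C@H](c3ccc(O)c(O)c3)[C@H]2CO)ccc1O` | target

**Total steps:** 8. **Longest linear sequence:** 8 (3-furoic acid → 12).

## Three steps most likely to fail
1. **Step 3, Paternò–Büchi reaction.** The 2-aryl-3-furoate may quench the aldehyde triplet, and the exo selectivity and diastereomer separability are unproven.
   Fallback (changes the approach): run the photocycloaddition on unsubstituted furan with vanillin acetate, which is well precedented. Open the adduct to the 3-substituted dihydrofuran carbinol and resolve it with a lipase. Then install C8 by Vilsmeier formylation and C7 by Rh-catalyzed conjugate arylation of the β-alkoxy enal. Finally, trap the 3,4-cis isomer as the lactol and reduce it.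
2. **Step 4, hydrogenation of the push–pull tetrasubstituted alkene.** It may be unreactive or non-selective.
   Fallback (changes the order and mechanism): open the oxetane first with Et3SiH/BF3 directly on 7, then reduce the resulting dihydrofuran enoate by ionic hydrogenation (Et3SiH/TFA), with protonation anti to the carbinol.
3. **Step 6, C7 epimerization with lactonization.** It could give an incomplete exo:endo ratio, or ionize C7′ or cleave benzyl ethers.
   Fallback (changes how C7 is set): redesign Steps 1–4 around a 2-methoxy-furoate so that C7 is an acetal. Then do a Lewis-acid Friedel–Crafts C-arylation with 1,2-bis(benzyloxy)benzene, with the nucleophile approaching anti to the C8/C8′ substituents.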